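**Retrosynthetic overview**

1. The target is a 6,8-diformyl-5,7-dihydroxychroman whose dihydropyran ring is trans-fused across C1–C10 of a (4Z)-cyclodecene. The ether oxygen sits on the tertiary, methyl-bearing C10 and the benzylic carbon C1' on the adjacent C1; this O–C10/C1'–C1 pattern in the pyran ring is the retron of an oxa-[4+2] addition of an o-quinone methide to an E-trisubstituted ring olefin, and it is what makes the key step possible.
2. Last disconnection: O–C10 and C1'–C1, giving an o-quinone methide (made in the flask from diformylphloroglucinol and 3-methylbutanal) and the (7R)-(1(10)E,4Z)-germacradien-11-ol.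
3. The ten-membered ring is opened at C6–C7: a (Z)-allyl sulfide carbanion opens an (R)-epoxide, which sets C7 and frees the hydroxyisopropyl group; the sulfur is then removed reductively.
4. The acyclic epoxy sulfide comes from neryl acetate (Z-olefin), E-selective allylic oxidation (E-olefin), enolate alkylation with a C5 hydroxy-ketone unit and CBS reduction (source of C7).
5. Ring order: the aromatic ring is bought as phloroglucinol; the ten-membered carbocycle is closed in step 9; the dihydropyran is closed last, in step 12.

Key step: step 12

Remark: the C4=C5 olefin is taken as drawn, cis (Z) inside the ten-membered ring. Terpenoid carbons carry germacrane numbers (ring C1–C10, C1 bonded to the benzylic carbon C1', C10 carrying the ether oxygen and a methyl, C7 carrying C11); acyclic intermediates are numbered as farnesyl chains.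

**Route**

Step 1
Reactants: 1 neryl acetate [(2Z)-3,7-dimethylocta-2,6-dien-1-yl acetate]
Product: 2 (2Z,6E)-8-hydroxy-3,7-dimethylocta-2,6-dien-1-yl acetate
Conditions: SeO2 (cat.), t-BuOOH, salicylic acid (cat.), CH2Cl2, rt
Reagents that add atoms: selenium dioxide, O=[Se]=O (catalytic oxygen carrier); tert-butyl hydroperoxide, CC(C)(C)OO (terminal oxidant)
Why: Catalytic SeO2 allylic oxidation (ene reaction followed by a [2,3]-sigmatropic shift) should attack the electron-richer distal trisubstituted olefin at its E-methyl group, so that the new CH2OH is trans to the chain, while the neryl Z-olefin is deactivated by the allylic acetate and keeps its geometry.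

Step 2
Reactants: 2 (2Z,6E)-8-hydroxy-3,7-dimethylocta-2,6-dien-1-yl acetate
Product: 3 (2Z,6E)-8-bromo-3,7-dimethylocta-2,6-dien-1-yl acetate
Conditions: CBr4, PPh3, CH2Cl2, 0 °C
Reagents that add atoms: carbon tetrabromide, BrC(Br)(Br)Br
Why: The Appel reaction should convert the primary allylic alcohol into the bromide by SN2 displacement of the oxyphosphonium ion, without allylic transposition and without touching either olefin geometry or the acetate.

Step 3
Reactants: 4 3-hydroxy-3-methylbutan-2-one
Product: 5 3-methyl-3-(trimethylsilyloxy)butan-2-one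
Conditions: Me3SiCl, imidazole, DMF, rt
Reagents that add atoms: chlorotrimethylsilane, C[Si](C)(C)Cl
Why: Imidazole-promoted O-silylation masks the tertiary hydroxyl so that the methyl ketone can be enolised cleanly and later reduced under catalyst control.

Step 4
Reactants: 5 3-methyl-3-(trimethylsilyloxy)butan-2-one; 3 (2Z,6E)-8-bromo-3,7-dimethylocta-2,6-dien-1-yl acetate
Product: 7 (2Z,6E)-3,7,11-trimethyl-10-oxo-11-(trimethylsilyloxy)dodeca-2,6-dien-1-yl acetate, via lithium enolate 6 (not isolated)
Conditions: LiN(iPr)2, THF, −78 °C; then 3, DMPU, −78 → −30 °C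
Reagents that add atoms: none
Why: The ketone has a single enolisable position, and its kinetic lithium enolate should be C-alkylated (SN2 enolate alkylation) by the reactive primary allylic bromide at low temperature faster than it attacks the acetate, which forms the C8–C9 bond of the farnesyl chain with both olefin geometries intact.

Step 5
Reactants: 7 (2Z,6E)-3,7,11-trimethyl-10-oxo-11-(trimethylsilyloxy)dodeca-2,6-dien-1-yl acetate
Product: 9 (2Z,6E,10S)-10,11-dihydroxy-3,7,11-trimethyldodeca-2,6-dien-1-yl acetate, via silyl ether carbinol 8 (not isolated)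
Conditions: (R)-1-methyl-3,3-diphenyltetrahydro-1H,3H-pyrrolo[1,2-c][1,3,2]oxazaborole [(R)-Me-CBS] (20 mol %), catecholborane, toluene, −78 → −40 °C; then MeOH, PPTS, rt
Reagents that add atoms: none
Why: In the Corey–Bakshi–Shibata reduction the oxazaborolidine binds the ketone with the siloxy-tert-alkyl group as the large substituent, so the (R)-catalyst should deliver hydride to the face that gives the (10S)-carbinol, catecholborane at low temperature spares olefins and acetate, and mild acidic methanolysis then removes the silyl ether.

Step 6
Reactants: 9 (2Z,6E,10S)-10,11-dihydroxy-3,7,11-trimethyldodeca-2,6-dien-1-yl acetate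
Product: 10 (2Z,6E,10S)-11-hydroxy-10-(methanesulfonyloxy)-3,7,11-trimethyldodeca-2,6-dien-1-yl acetate
Conditions: MsCl, Et3N, CH2Cl2, −20 °C
Reagents that add atoms: methanesulfonyl chloride, CS(=O)(=O)Cl
Why: Sulfonylation should occur only at the secondary hydroxyl because the neighbouring tertiary hydroxyl is too hindered, and the C10 configuration is untouched.

Step 7
Reactants: 10 (2Z,6E,10S)-11-hydroxy-10-(methanesulfonyloxy)-3,7,11-trimethyldodeca-2,6-dien-1-yl acetate
Product: 11 (2Z,6E)-9-[(2R)-3,3-dimethyloxiran-2-yl]-3,7-dimethylnona-2,6-dien-1-ol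
Conditions: K2CO3, MeOH, rt
Reagents that add atoms: none
Why: The tertiary alkoxide displaces the adjacent mesylate in an intramolecular Williamson reaction (SN2, inversion at C10) to give the (R)-epoxide, and the same medium removes the acetate by transesterification.

Step 8
Reactants: 11 (2Z,6E)-9-[(2R)-3,3-dimethyloxiran-2-yl]-3,7-dimethylnona-2,6-dien-1-ol
Product: 12 (2R)-2-[(3E,7Z)-3,7-dimethyl-9-(phenylsulfanyl)nona-3,7-dien-1-yl]-3,3-dimethyloxirane
Conditions: PhSSPh, n-Bu3P, THF, rt
Reagents that add atoms: diphenyl disulfide, c1ccc(SSc2ccccc2)cc1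
Why: In this Mitsunobu-type thioetherification (disulfide/phosphine) the primary allylic hydroxyl is activated as an alkoxyphosphonium ion and displaced by thiophenolate in an SN2 manner, which should keep the Z-olefin in place and leave the trisubstituted epoxide alone.

Step 9
Reactants: 12 (2R)-2-[(3E,7Z)-3,7-dimethyl-9-(phenylsulfanyl)nona-3,7-dien-1-yl]-3,3-dimethyloxirane
Product: 14 2-[(3Z,7E)-4,8-dimethyl-2-(phenylsulfanyl)cyclodeca-3,7-dien-1-yl]propan-2-ol (ring C1 configured as in 15 and formally 1S because of the sulfur substituent; either configuration at the sulfur-bearing carbon), via α-lithio sulfide 13 (not isolated)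
Conditions: n-BuLi, DABCO, THF (0.005 M), −78 → −20 °C; then H2O
Reagents that add atoms: none
Why: Intramolecular SN2 opening of the epoxide at its secondary carbon by the α-lithiated (Z)-allyl phenyl sulfide (a carbanion macrocyclisation with close precedent in the all-E farnesyl series) closes the ten-membered ring through the C6–C7 bond, inverts the (R)-epoxide carbon into the required C7 configuration and releases the hydroxyisopropyl group, while low temperature preserves the Z geometry of the allyl anion, high dilution suppresses intermolecular alkylation, and the new sulfur-bearing centre is removed in step 10.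

Step 10
Reactants: 14 2-[(3Z,7E)-4,8-dimethyl-2-(phenylsulfanyl)cyclodeca-3,7-dien-1-yl]propan-2-ol
Product: 15 2-[(1R,3Z,7E)-4,8-dimethylcyclodeca-3,7-dien-1-yl]propan-2-ol (the (7R)-(1(10)E,4Z)-germacradien-11-ol)
Conditions: Li, EtNH2, THF, −78 °C; then H2O
Reagents that add atoms: none
Why: Dissolving-metal (Birch-type) reductive cleavage of the allylic C–S bond gives an allyl anion that should be protonated at the former sulfur-bearing carbon, which returns the trisubstituted C4=C5 olefin in its Z form because at −78 °C protonation is faster than rotation of the allyl anion, and isolated olefins and the tertiary alcohol are inert.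

Step 11
Reactants: 16 phloroglucinol (benzene-1,3,5-triol)
Product: 18 2,4,6-trihydroxybenzene-1,3-dicarbaldehyde, via bis(iminium) salt 17 (not isolated)
Conditions: POCl3 (2.2 equiv), DMF (2.2 equiv), 1,4-dioxane, 0 °C → rt; then H2O
Reagents that add atoms: N,N-dimethylformamide, CN(C)C=O; water, O
Why: Double Vilsmeier–Haack formylation of the strongly activated ring should stop at the dialdehyde under stoichiometric control because each formyl group deactivates the ring, and hydrolysis of the iminium groups delivers the aldehydes.

Step 12
Reactants: 15 2-[(1R,3Z,7E)-4,8-dimethylcyclodeca-3,7-dien-1-yl]propan-2-ol; 18 2,4,6-trihydroxybenzene-1,3-dicarbaldehyde; 19 3-methylbutanal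
Product: 21 target CNP0570248.1, via o-quinone methide 20 (not isolated)
Conditions: 15 (1.0 equiv), 18 (1.5 equiv), 19 (2.0 equiv), ethylenediammonium diacetate (20 mol %), MeCN, 4 Å molecular sieves, 25 → 40 °C
Reagents that add atoms: none
Why: Amine-salt-catalysed Knoevenagel condensation of 18 with 19 and loss of water gives the (E)-o-quinone methide 20, whose electron-poor 1-oxadiene adds in an inverse-electron-demand oxa-[4+2] cycloaddition to the strained, electron-rich E-trisubstituted C1=C10 olefin of 15: the C1'–C1 bond forms first at the less substituted olefin carbon and the phenolic oxygen then closes onto the developing tertiary centre, which is the O–C10 bond that completes the dihydropyran. The closest known reaction type is the biomimetic three-component domino Knoevenagel/hetero-Diels–Alder coupling of formylated phloroglucinols with aldehydes and terpene olefins, including strained medium-ring sesquiterpenes. The one new ring, the dihydropyran of the chroman, is closed in the [4+2] mode, suprafacial on both partners (in the stepwise limit a six-membered collapse of phenoxide onto the C10 cation). C10 and C1 arise from suprafacial addition to the E-olefin, which fixes the trans ring fusion, and their absolute sense should follow from attack on the outer face of the olefin in the conformer that keeps the C7 hydroxyisopropyl group pseudo-equatorial and the C10 methyl on the ring face opposite H-7, so that the existing 7R centre controls 10R and 1S; C1' (S) is set by the E geometry of 20 together with the orientation that places H-1 and C9, not the C2 methylene and the C10 methyl, under the heterodiene, which leaves isobutyl and C2 trans. The step needs site selectivity for the E over the Z olefin (secured by the strain and higher HOMO of the E-olefin in the ten-membered ring), regioselectivity (oxygen to the more substituted carbon, secured by Markovnikov polarisation) and facial selectivity (secured by peripheral attack on the conformationally biased ring), and it must outrun transannular capture of the C10 cation, which the near-neutral, non-ionising medium and the concerted character of the cycloaddition should ensure.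

**Compound list**

1 | neryl acetate, (2Z)-3,7-dimethylocta-2,6-dien-1-yl acetate | CC(C)=CCC/C(C)=C\COC(C)=O | starting material
2 | (2Z,6E)-8-hydroxy-3,7-dimethylocta-2,6-dien-1-yl acetate | OC/C(C)=C/CC/C(C)=C\COC(C)=O | intermediate
3 | (2Z,6E)-8-bromo-3,7-dimethylocta-2,6-dien-1-yl acetate | BrC/C(C)=C/CC/C(C)=C\COC(C)=O | intermediate
4 | 3-hydroxy-3-methylbutan-2-one | CC(=O)C(C)(C)O | starting material
5 | 3-methyl-3-(trimethylsilyloxy)butan-2-one | CC(=O)C(C)(C)O[Si](C)(C)C | intermediate
6 | lithium enolate of 5, lithium 3-methyl-3-(trimethylsilyloxy)but-1-en-2-olate | [Li]OC(=C)C(C)(C)O[Si](C)(C)C | intermediate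
7 | (2Z,6E)-3,7,11-trimethyl-10-oxo-11-(trimethylsilyloxy)dodeca-2,6-dien-1-yl acetate | CC(C)(O[Si](C)(C)C)C(=O)CC/C(C)=C/CC/C(C)=C\COC(C)=O | intermediate
8 | (2Z,6E,10S)-10-hydroxy-3,7,11-trimethyl-11-(trimethylsilyloxy)dodeca-2,6-dien-1-yl acetate | CC(C)(O[Si](C)(C)C)[C@@H](O)CC/C(C)=C/CC/C(C)=C\COC(C)=O | intermediate
9 | (2Z,6E,10S)-10,11-dihydroxy-3,7,11-trimethyldodeca-2,6-dien-1-yl acetate | CC(C)(O)[C@@H](O)CC/C(C)=C/CC/C(C)=C\COC(C)=O | intermediate
10 | (2Z,6E,10S)-11-hydroxy-10-(methanesulfonyloxy)-3,7,11-trimethyldodeca-2,6-dien-1-yl acetate | CC(C)(O)[C@@H](OS(C)(=O)=O)CC/C(C)=C/CC/C(C)=C\COC(C)=O | intermediate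
11 | (2Z,6E)-9-[(2R)-3,3-dimethyloxiran-2-yl]-3,7-dimethylnona-2,6-dien-1-ol, the (2Z,6E,10R)-10,11-epoxyfarnesol | CC1(C)O[C@@H]1CC/C(C)=C/CC/C(C)=C\CO | intermediate
12 | (2R)-2-[(3E,7Z)-3,7-dimethyl-9-(phenylsulfanyl)nona-3,7-dien-1-yl]-3,3-dimethyloxirane | CC1(C)O[C@@H]1CC/C(C)=C/CC/C(C)=C\CSc1ccccc1 | intermediate
13 | α-lithio derivative of 12 (lithium on the carbon bearing sulfur) | CC1(C)O[C@@H]1CC/C(C)=C/CC/C(C)=C\C([Li])Sc1ccccc1 | intermediate
14 | 2-[(3Z,7E)-4,8-dimethyl-2-(phenylsulfanyl)cyclodeca-3,7-dien-1-yl]propan-2-ol, ring C1 as in 15 (formally 1S), mixture at the sulfur-bearing carbon | C/C1=C/C(Sc2ccccc2)[C@H](C(C)(C)O)CC/C(C)=C/CC1 | intermediate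
15 | 2-[(1R,3Z,7E)-4,8-dimethylcyclodeca-3,7-dien-1-yl]propan-2-ol | C/C1=C/C[C@H](C(C)(C)O)CC/C(C)=C/CC1 | intermediate
16 | phloroglucinol, benzene-1,3,5-triol | Oc1cc(O)cc(O)c1 | starting material
17 | bis(dimethyliminium) dichloride of 18 | C[N+](C)=Cc1c(O)cc(O)c(C=[N+](C)C)c1O.[Cl-].[Cl-] | intermediate
18 | 2,4,6-trihydroxybenzene-1,3-dicarbaldehyde | O=Cc1c(O)cc(O)c(C=O)c1O | intermediate
19 | 3-methylbutanal | CC(C)CC=O | starting material
20 | (E)-o-quinone methide, 2,4-dihydroxy-5-(3-methylbutylidene)-6-oxocyclohexa-1,3-diene-1,3-dicarbaldehyde | O=C1C(C=O)=C(O)C(C=O)=C(O)/C1=C\CC(C)C | intermediate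
21 | target CNP0570248.1: 6,8-diformyl-5,7-dihydroxy-4-isobutyl-2-methylchroman trans-fused at C2–C3 (germacrane C10–C1) to a (4Z)-cyclodecene carrying the 7-(2-hydroxypropan-2-yl) group; 1S,1'S,7R,10R in germacrane numbering | C/C1=C/C[C@H](C(C)(C)O)CC[C@@]2(C)Oc3c(C=O)c(O)c(C=O)c(O)c3[C@@H](CC(C)C)[C@@H]2CC1 | target

**Step count and risks**

Total step count: 12. Longest linear sequence: 10 steps (steps 1, 2, 4, 5, 6, 7, 8, 9, 10 and 12, from neryl acetate).

Steps most likely to fail:

Step 12. The quinone methide may be consumed by conjugate addition of a second molecule of 18 faster than the hindered trisubstituted olefin traps it. Acid from the phenol may also start transannular cyclisation of 15, and facial discrimination on the mobile ten-membered ring may be incomplete. The fallback sets out from 18 (with 19) and comes back to the route at 21; it generates the same heterodiene by oxidation instead of condensation. 18 and 19 are first joined by reductive alkylation (Hantzsch ester, L-proline cat., CH2Cl2, rt) to 2,4,6-trihydroxy-5-(3-methylbutyl)benzene-1,3-dicarbaldehyde F1, a fully substituted phenol that cannot act as a carbon nucleophile. F1 is then dehydrogenated at the benzylic position with DDQ in MeNO2 at 0 °C in the presence of 15. This releases 20 slowly, without amine, acid or free 18, and the cycloaddition should give 21.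

Step 9. Intermolecular alkylation, base-induced isomerisation of the epoxide to an allylic alcohol, or reaction of the allyl anion at its γ-terminus may outrun closure of the ten-membered ring. The fallback sets out from 11 and comes back to the route at 15, so that step 10 is bypassed as well. It uses a sulfone-stabilised carbanion, which is less basic, reacts at the α-carbon and tolerates slow addition at higher temperature. 11 is converted with N-chlorosuccinimide and Me2S (CH2Cl2, −20 °C) into (2R)-2-[(3E,7Z)-9-chloro-3,7-dimethylnona-3,7-dien-1-yl]-3,3-dimethyloxirane F2. Sodium p-toluenesulfinate in DMF then gives (2R)-2-[(3E,7Z)-3,7-dimethyl-9-(4-methylbenzenesulfonyl)nona-3,7-dien-1-yl]-3,3-dimethyloxirane F3. F3 is cyclised with LiN(SiMe3)2 in THF under high dilution (−78 → 0 °C) to 2-[(3Z,7E)-4,8-dimethyl-2-(4-methylbenzenesulfonyl)cyclodeca-3,7-dien-1-yl]propan-2-ol F4. F4 is desulfonylated with LiBHEt3 and catalytic [1,3-bis(diphenylphosphino)propane]PdCl2 in THF at 0 °C, with hydride delivery to the less substituted end of the allyl–palladium intermediate, to give 15.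

Step 10. The intermediate allyl anion may be protonated at its methyl-bearing terminus (olefin migration to C5=C6) or may lose its Z geometry before protonation. The fallback sets out from 14 and comes back to the route at 15; it replaces dissolving-metal cleavage by hydride transfer within an allyl–palladium complex. 14 is oxidised chemoselectively at sulfur ((NH4)6Mo7O24 cat., H2O2, EtOH, 0 °C) to 2-[(3Z,7E)-2-(benzenesulfonyl)-4,8-dimethylcyclodeca-3,7-dien-1-yl]propan-2-ol F5. F5 is reduced with LiBHEt3 and catalytic [1,3-bis(diphenylphosphino)propane]PdCl2 in THF at 0 °C to 15.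

Further compounds
F1 | step 12 | 2,4,6-trihydroxy-5-(3-methylbutyl)benzene-1,3-dicarbaldehyde | CC(C)CCc1c(O)c(C=O)c(O)c(C=O)c1O
F2 | step 9 | (2R)-2-[(3E,7Z)-9-chloro-3,7-dimethylnona-3,7-dien-1-yl]-3,3-dimethyloxirane | CC1(C)O[C@@H]1CC/C(C)=C/CC/C(C)=C\CCl
F3 | step 9 | (2R)-2-[(3E,7Z)-3,7-dimethyl-9-(4-methylbenzenesulfonyl)nona-3,7-dien-1-yl]-3,3-dimethyloxirane | CC1(C)O[C@@H]1CC/C(C)=C/CC/C(C)=C\CS(=O)(=O)c1ccc(C)cc1
F4 | step 9 | 2-[(3Z,7E)-4,8-dimethyl-2-(4-methylbenzenesulfonyl)cyclodeca-3,7-dien-1-yl]propan-2-ol | C/C1=C/C(S(=O)(=O)c2ccc(C)cc2)[C@H](C(C)(C)O)CC/C(C)=C/CC1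
F5 | step 10 | 2-[(3Z,7E)-2-(benzenesulfonyl)-4,8-dimethylcyclodeca-3,7-dien-1-yl]propan-2-ol | C/C1=C/C(S(=O)(=O)c2ccccc2)[C@H](C(C)(C)O)CC/C(C)=C/CC1
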